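The target is epicatechin-(4β→6)-catechin-(4α→6)-catechin. It is cut at C4–C4a of the middle and bottom units. In both, interflavan carbon C6 of ring A lies para to C8a, the carbon that carries O1. Before closure each ring A is thus a symmetric 4-substituted 3,5-dibenzyloxyphenyl ether with two equivalent ortho C–H carbons, and no 4→8 isomer can form. One gold-catalysed twofold 6-endo-dig hydroarylation closes both pyran rings as flav-3-enes. Its precursor is a bis(aryl propargyl ether) chain that hangs from C4 of benzylated epicatechin and already holds both C2 centres. Syn hydroboration anti to each C2 aryl group then sets C3 and C4; hydrogenolysis ends the route.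

Key step: step 16

Assumption: which ProPhenol antipode gives the S alcohol is settled by a test run with chiral HPLC. Both antipodes are sold, so the plan does not depend on the answer.

Remark on regiocontrol: a 3,5-dibenzyloxyphenol would be attacked next to its free hydroxyl, both by the C4 cation and by iodine. Both rings A are therefore grown from threefold-symmetric phloroglucinol, and the para oxygen is told apart afterwards.

Remark on descriptors: at the propargylic carbon the alkynyl group outranks aryl when it carries SiMe3 or aryl and ranks below aryl when it carries H. R/S therefore changes in steps 2, 14 and 15 without any change in space.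

Step 1
Reactants: 1 3,4-bis(benzyloxy)benzaldehyde; 2 (trimethylsilyl)acetylene
Product: 3 (S)-1-[3,4-bis(benzyloxy)phenyl]-3-(trimethylsilyl)prop-2-yn-1-ol
Conditions: Me2Zn (3 equiv), ProPhenol (10 mol %, antipode giving the S alcohol), Ph3PO (20 mol %), toluene, 0 °C; aq NH4Cl
Reagents that add atoms: none
Why: Catalytic asymmetric alkynylation: the alkynylzinc made from 2 and Me2Zn adds to the aromatic aldehyde inside the dinuclear zinc–ProPhenol complex, whose chiral pocket selects the aldehyde face and so sets the carbinol centre that becomes, after inversion, C2 of both catechin units.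

Step 2
Reactants: 3 (S)-silyl alkynol
Product: 4 (R)-1-[3,4-bis(benzyloxy)phenyl]prop-2-yn-1-ol
Conditions: K2CO3 (0.2 equiv), MeOH, 0 °C → rt
Reagents that add atoms: none
Why: Base-catalysed protodesilylation of a C(sp)–SiMe3 bond in methanol is routine and does not touch the carbinol centre, whose descriptor changes from S to R only because ethynyl ranks below aryl.

Step 3
Reactants: 5 phloroglucinol (anhydrous, 5 equiv); 3 (S)-silyl alkynol
Product: 6 5-{[(R)-1-[3,4-bis(benzyloxy)phenyl]-3-(trimethylsilyl)prop-2-yn-1-yl]oxy}benzene-1,3-diol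
Conditions: PPh3, DIAD, THF, −20 → 0 °C
Reagents that add atoms: none
Why: Mitsunobu etherification replaces the activated hydroxyl by SN2 with inversion (S to R, the later C2 of the bottom unit); the three hydroxyls of 5 are equivalent, and its excess suppresses a second etherification and captures the oxyphosphonium ion before it can ionise.

Step 4
Reactants: 6 resorcinol monoether
Product: 7 5-{[(R)-1-[3,4-bis(benzyloxy)phenyl]-3-(trimethylsilyl)prop-2-yn-1-yl]oxy}-2-iodobenzene-1,3-diol
Conditions: I2 (1.0 equiv), NaHCO3, THF/H2O, 0 °C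
Reagents that add atoms: iodine, II
Why: Electrophilic aromatic iodination of resorcinols with I2 and bicarbonate goes to the carbon between the two hydroxyls, a preference reinforced here by the para ether oxygen and by the bulky secondary ether that screens the other two ring carbons.

Step 5
Reactants: 7 iodoresorcinol ether
Product: 8 1,3-bis(benzyloxy)-2-iodo-5-{[(R)-1-[3,4-bis(benzyloxy)phenyl]-3-(trimethylsilyl)prop-2-yn-1-yl]oxy}benzene (bottom-ring iodide)
Conditions: BnBr, K2CO3, dry acetone, rt → 40 °C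
Reagents that add atoms: benzyl bromide, BrCc1ccccc1
Why: Williamson ether synthesis on the two acidic phenols; aprotic, dry conditions leave the C–SiMe3 bond, the C–I bond and the propargylic centre alone.

Step 6
Reactants: 9 (−)-epicatechin
Product: 10 5,7,3',4'-tetra-O-benzyl-(−)-epicatechin
Conditions: BnBr (4.4 equiv), K2CO3, DMF, 0 °C → rt, argon
Reagents that add atoms: benzyl bromide, BrCc1ccccc1
Why: Williamson benzylation with a carbonate base reaches only the four phenols, leaves the secondary 3-OH free and is too mild to epimerise C2 through ring opening.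

Step 7
Reactants: 10 tetra-O-benzylepicatechin
Product: 11 3,5,7,3',4'-penta-O-benzyl-(−)-epicatechin
Conditions: NaH, BnBr, DMF, 0 °C → rt
Reagents that add atoms: benzyl bromide, BrCc1ccccc1
Why: Williamson benzylation of the remaining secondary alkoxide, needed so that no aliphatic hydroxyl of the top unit can compete in the later Mitsunobu step.

Step 8
Reactants: 11 penta-O-benzylepicatechin
Product: 12 4β-(2-ethoxyethoxy)-3,5,7,3',4'-penta-O-benzylepicatechin (2,3-cis-3,4-trans)
Conditions: DDQ, 2-ethoxyethanol, CH2Cl2, rt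
Reagents that add atoms: 2-ethoxyethanol, CCOCCO
Why: Benzylic oxidation by hydride abstraction: DDQ takes the hydride from C4, the position activated by O1 and the 5,7-dibenzyloxy ring A, and the alcohol adds to the cation from the β face, opposite the 2-aryl and 3-benzyloxy groups.

Step 9
Reactants: 12 C4 ether; 5 phloroglucinol (5 equiv)
Product: 13 penta-O-benzylepicatechin-(4β→2)-phloroglucinol (2,3-cis-3,4-trans)
Conditions: BF3·OEt2 (0.2 equiv), CH2Cl2/THF, −30 → 0 °C
Reagents that add atoms: none
Why: Friedel–Crafts alkylation: the Lewis acid regenerates the C4 cation, any of the three equivalent C–H carbons of 5 attacks it from the β face opposite the 2-aryl and 3-benzyloxy groups, which sets C4 as 3,4-trans as is the rule in the 2,3-cis series, and the excess of 5 prevents a second alkylation.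

Step 10
Reactants: 13 phloroglucinol adduct
Product: 14 4β-[2,6-dihydroxy-4-(triisopropylsilyloxy)phenyl]-penta-O-benzylepicatechin
Conditions: TIPSCl (1.05 equiv), imidazole, DMF, 0 °C
Reagents that add atoms: triisopropylsilyl chloride, CC(C)[Si](Cl)(C(C)C)C(C)C
Why: Silyl ether formation under steric control: the bulky chlorosilane reaches only the hydroxyl para to the flavanyl group, which has two C–H neighbours, whereas the other two are flanked by the branched C4 substituent.

Step 11
Reactants: 14 para-silyl ether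
Product: 15 4β-[2,6-bis(benzyloxy)-4-(triisopropylsilyloxy)phenyl]-penta-O-benzylepicatechin
Conditions: NaH, BnBr, DMF, 0 °C → rt
Reagents that add atoms: benzyl bromide, BrCc1ccccc1
Why: Williamson benzylation of the two hindered phenoxides; the triisopropylsilyl aryl ether tolerates NaH and does not migrate.

Step 12
Reactants: 15 silyl ether
Product: 16 4β-[2,6-bis(benzyloxy)-4-hydroxyphenyl]-penta-O-benzylepicatechin (middle-ring phenol)
Conditions: Bu4NF, THF, 0 °C; aq NH4Cl
Reagents that add atoms: none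
Why: Fluoride-induced cleavage of the Si–O bond frees the one phenol that will become O1 of the middle unit and affects no benzyl ether.

Step 13
Reactants: 16 middle-ring phenol; 4 (R)-alkynol
Product: 17 4β-{2,6-bis(benzyloxy)-4-[(S)-1-(3,4-dibenzyloxyphenyl)prop-2-ynyloxy]phenyl}-penta-O-benzylepicatechin
Conditions: PPh3, DIAD, toluene, −20 → 0 °C
Reagents that add atoms: none
Why: Mitsunobu etherification with SN2 inversion turns the R alcohol into the S ether and thereby sets C2 of the middle unit; the unhindered para phenol, the non-polar solvent and the low temperature favour direct displacement over ionisation.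

Step 14
Reactants: 17 terminal alkyne; 8 bottom-ring iodide (slight excess)
Product: 18 silyl-capped bis(aryl propargyl ether): 17 carrying at its alkyne terminus the 2,6-bis(benzyloxy)-4-[(R)-1-(3,4-dibenzyloxyphenyl)-3-(trimethylsilyl)prop-2-ynyloxy]phenyl group (inner centre now R by rank change)
Conditions: Pd(PPh3)2Cl2 (5 mol %), CuI (10 mol %), Et3N/THF, 50 °C, degassed
Reagents that add atoms: none
Why: Sonogashira coupling of a terminal alkyne with an aryl iodide; the iodide is electron-rich and doubly ortho-substituted, hence the mild heating, while the silyl cap keeps the second alkyne out of the reaction and triethylamine is too weak to deprotonate the propargylic C–H.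

Step 15
Reactants: 18 silyl-capped bis(ether)
Product: 19 bis(aryl propargyl ether) precursor: 18 with C≡C–H in place of C≡C–SiMe3 (inner centre R, outer centre S)
Conditions: K2CO3 (0.2 equiv), MeOH/THF, 0 °C → rt
Reagents that add atoms: none
Why: Base-catalysed protodesilylation as in step 2, short and cold so that neither propargylic C–H is deprotonated.

Step 16
Reactants: 19 bis(aryl propargyl ether) precursor
Product: 21 trideca-O-benzyl epicatechin-(4β→6)-(2S)-flav-3-ene-(4→6)-(2S)-flav-3-ene, via bottom-closed mono(flav-3-ene) 20 (not isolated)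
Conditions: Ph3PAuNTf2 (10 mol %), 4 Å MS, CH2Cl2 (0.02 M), −10 °C → rt, dark
Reagents that add atoms: none
Why: Cationic monovalent gold binds each alkyne, an ortho C–H carbon of the tethered trioxygenated ring attacks the alkyne carbon remote from the ether carbon, and rearomatisation with protodeauration releases the 2H-chromene and the catalyst; the unhindered terminal alkyne should react first (20), the internal one second. The reaction type is the known gold-catalysed intramolecular hydroarylation (cycloisomerisation) of aryl propargyl ethers to 2H-chromenes, known for terminal and for aryl-capped alkynes and used here twice in one flask. Ring C of the bottom unit and ring C of the middle unit both close in the 6-endo-dig mode, forming C4–C4a in each; the 5-exo mode would give a strained alkylidene dihydrobenzofuran and is further disfavoured at the internal alkyne because the 2,6-dibenzyloxyaryl group stabilises positive charge on the carbon that becomes C4. No stereocentre is formed, and the two C2 centres pass through unchanged as long as their C–O bonds do not ionise, which a silver-free and acid-free catalyst, molecular sieves, low temperature and exclusion of light are meant to ensure. Site selectivity needs no control, since in each ring A the two ortho carbons are equivalent (C6 para to C8a) and either closure gives the 4→6 link. Chemoselectivity is needed against 5-endo attack of a flanking benzyloxy oxygen on the internal alkyne, and the much higher carbon nucleophilicity of the phloroglucinol-type ring together with the polarisation of the alkyne away from that mode should provide it.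

Step 17
Reactants: 21 bis(flav-3-ene)
Product: 23 trideca-O-benzyl epicatechin-(4β→6)-catechin-(4α→6)-catechin (3-OH free in the middle and bottom units), via bis(C3-borane) adduct 22 (not isolated)
Conditions: BH3·THF (excess), THF, 0 °C → rt; then NaOH, H2O2, 0 °C
Reagents that add atoms: hydrogen peroxide, OO; borane–tetrahydrofuran, B.C1CCOC1 (its boron stays only in 22)
Why: Hydroboration–oxidation: BH3 adds syn across each C3=C4 bond from the face opposite the C2 aryl group with boron on C3 (away from the carbon bound to electron-rich ring A and, in the middle unit, away from the fully substituted C4), and oxidation with retention gives the 2,3-trans alcohol in both units and the 3,4-trans (4α) aryl group in the middle unit, as known for flav-3-enes.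

Step 18
Reactants: 23 trideca-O-benzyl trimer
Product: 24 epicatechin-(4β→6)-catechin-(4α→6)-catechin (target)
Conditions: H2 (1 atm), Pd(OH)2/C, THF/MeOH/H2O, rt
Reagents that add atoms: none
Why: Catalytic hydrogenolysis of benzyl ethers under neutral conditions is the standard last step for benzylated proanthocyanidins and leaves the C2–O1 bonds, the interflavan bonds and all eight stereocentres untouched.

Compound list
1 | 3,4-bis(benzyloxy)benzaldehyde | O=Cc1ccc(OCc2ccccc2)c(OCc2ccccc2)c1 | starting material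
2 | (trimethylsilyl)acetylene | C#C[Si](C)(C)C | starting material
3 | (S)-1-[3,4-bis(benzyloxy)phenyl]-3-(trimethylsilyl)prop-2-yn-1-ol | O[C@@H](c1ccc(OCc2ccccc2)c(OCc2ccccc2)c1)C#C[Si](C)(C)C | intermediate
4 | (R)-1-[3,4-bis(benzyloxy)phenyl]prop-2-yn-1-ol | O[C@@H](c1ccc(OCc2ccccc2)c(OCc2ccccc2)c1)C#C | intermediate
5 | phloroglucinol | Oc1cc(O)cc(O)c1 | starting material
6 | (R)-propargyl monoether of phloroglucinol | Oc1cc(O)cc(O[C@H](c2ccc(OCc3ccccc3)c(OCc3ccccc3)c2)C#C[Si](C)(C)C)c1 | intermediate
7 | 2-iodo derivative of 6 | Oc1cc(O[C@H](c2ccc(OCc3ccccc3)c(OCc3ccccc3)c2)C#C[Si](C)(C)C)cc(O)c1I | intermediate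
8 | bottom-ring iodide | Ic1c(OCc9ccccc9)cc(O[C@H](c5ccc(OCc9ccccc9)c(OCc9ccccc9)c5)C#C[Si](C)(C)C)cc1OCc9ccccc9 | intermediate
9 | (−)-epicatechin | O[C@@H]1Cc2c(O)cc(O)cc2O[C@@H]1c1ccc(O)c(O)c1 | starting material
10 | 5,7,3',4'-tetra-O-benzylepicatechin | O(Cc9ccccc9)c1cc(OCc9ccccc9)c2c(c1)O[C@H](c5ccc(OCc9ccccc9)c(OCc9ccccc9)c5)[C@H](O)C2 | intermediate
11 | 3,5,7,3',4'-penta-O-benzylepicatechin | O(Cc9ccccc9)c1cc(OCc9ccccc9)c2c(c1)O[C@H](c5ccc(OCc9ccccc9)c(OCc9ccccc9)c5)[C@H](OCc9ccccc9)C2 | intermediate
12 | 4β-(2-ethoxyethoxy)-penta-O-benzylepicatechin | O(Cc9ccccc9)c1cc(OCc9ccccc9)c2c(c1)O[C@H](c5ccc(OCc9ccccc9)c(OCc9ccccc9)c5)[C@H](OCc9ccccc9)[C@H]2OCCOCC | intermediate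
13 | penta-O-benzylepicatechin-(4β→2)-phloroglucinol | O(Cc9ccccc9)c1cc(OCc9ccccc9)c2c(c1)O[C@H](c5ccc(OCc9ccccc9)c(OCc9ccccc9)c5)[C@H](OCc9ccccc9)[C@H]2c3c(O)cc(O)cc3O | intermediate
14 | para-O-triisopropylsilyl ether of 13 | O(Cc9ccccc9)c1cc(OCc9ccccc9)c2c(c1)O[C@H](c5ccc(OCc9ccccc9)c(OCc9ccccc9)c5)[C@H](OCc9ccccc9)[C@H]2c3c(O)cc(O[Si](C(C)C)(C(C)C)C(C)C)cc3O | intermediate
15 | di-O-benzyl derivative of 14 | O(Cc9ccccc9)c1cc(OCc9ccccc9)c2c(c1)O[C@H](c5ccc(OCc9ccccc9)c(OCc9ccccc9)c5)[C@H](OCc9ccccc9)[C@H]2c3c(OCc9ccccc9)cc(O[Si](C(C)C)(C(C)C)C(C)C)cc3OCc9ccccc9 | intermediate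
16 | middle-ring phenol | O(Cc9ccccc9)c1cc(OCc9ccccc9)c2c(c1)O[C@H](c5ccc(OCc9ccccc9)c(OCc9ccccc9)c5)[C@H](OCc9ccccc9)[C@H]2c3c(OCc9ccccc9)cc(O)cc3OCc9ccccc9 | intermediate
17 | (S)-propargyl ether of 16, terminal alkyne | O(Cc9ccccc9)c1cc(OCc9ccccc9)c2c(c1)O[C@H](c5ccc(OCc9ccccc9)c(OCc9ccccc9)c5)[C@H](OCc9ccccc9)[C@H]2c3c(OCc9ccccc9)cc(O[C@H](c5ccc(OCc9ccccc9)c(OCc9ccccc9)c5)C#C)cc3OCc9ccccc9 | intermediate
18 | silyl-capped bis(aryl propargyl ether) | O(Cc9ccccc9)c1cc(OCc9ccccc9)c2c(c1)O[C@H](c5ccc(OCc9ccccc9)c(OCc9ccccc9)c5)[C@H](OCc9ccccc9)[C@H]2c3c(OCc9ccccc9)cc(O[C@H](c5ccc(OCc9ccccc9)c(OCc9ccccc9)c5)C#Cc4c(OCc9ccccc9)cc(O[C@H](c5ccc(OCc9ccccc9)c(OCc9ccccc9)c5)C#C[Si](C)(C)C)cc4OCc9ccccc9)cc3OCc9ccccc9 | intermediate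
19 | bis(aryl propargyl ether) precursor of the key step | O(Cc9ccccc9)c1cc(OCc9ccccc9)c2c(c1)O[C@H](c5ccc(OCc9ccccc9)c(OCc9ccccc9)c5)[C@H](OCc9ccccc9)[C@H]2c3c(OCc9ccccc9)cc(O[C@H](c5ccc(OCc9ccccc9)c(OCc9ccccc9)c5)C#Cc4c(OCc9ccccc9)cc(O[C@H](c5ccc(OCc9ccccc9)c(OCc9ccccc9)c5)C#C)cc4OCc9ccccc9)cc3OCc9ccccc9 | intermediate
20 | bottom-closed mono(flav-3-ene), not isolated | O(Cc9ccccc9)c1cc(OCc9ccccc9)c2c(c1)O[C@H](c5ccc(OCc9ccccc9)c(OCc9ccccc9)c5)[C@H](OCc9ccccc9)[C@H]2c3c(OCc9ccccc9)cc(O[C@H](c5ccc(OCc9ccccc9)c(OCc9ccccc9)c5)C#Cc4c(OCc9ccccc9)cc6c(c4OCc9ccccc9)C=C[C@@H](c5ccc(OCc9ccccc9)c(OCc9ccccc9)c5)O6)cc3OCc9ccccc9 | intermediate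
21 | 4→6 linked bis(flav-3-ene), product of the key step | O(Cc9ccccc9)c1cc(OCc9ccccc9)c2c(c1)O[C@H](c5ccc(OCc9ccccc9)c(OCc9ccccc9)c5)[C@H](OCc9ccccc9)[C@H]2c3c(OCc9ccccc9)cc7c(c3OCc9ccccc9)C(c4c(OCc9ccccc9)cc6c(c4OCc9ccccc9)C=C[C@@H](c5ccc(OCc9ccccc9)c(OCc9ccccc9)c5)O6)=C[C@@H](c5ccc(OCc9ccccc9)c(OCc9ccccc9)c5)O7 | intermediate
22 | bis(C3-borane) adduct, not isolated | O(Cc9ccccc9)c1cc(OCc9ccccc9)c2c(c1)O[C@H](c5ccc(OCc9ccccc9)c(OCc9ccccc9)c5)[C@H](OCc9ccccc9)[C@H]2c3c(OCc9ccccc9)cc7c(c3OCc9ccccc9)[C@@H](c4c(OCc9ccccc9)cc6c(c4OCc9ccccc9)C[C@H](B)[C@@H](c5ccc(OCc9ccccc9)c(OCc9ccccc9)c5)O6)[C@H](B)[C@@H](c5ccc(OCc9ccccc9)c(OCc9ccccc9)c5)O7 | intermediate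
23 | trideca-O-benzyl trimer | O(Cc9ccccc9)c1cc(OCc9ccccc9)c2c(c1)O[C@H](c5ccc(OCc9ccccc9)c(OCc9ccccc9)c5)[C@H](OCc9ccccc9)[C@H]2c3c(OCc9ccccc9)cc7c(c3OCc9ccccc9)[C@@H](c4c(OCc9ccccc9)cc6c(c4OCc9ccccc9)C[C@H](O)[C@@H](c5ccc(OCc9ccccc9)c(OCc9ccccc9)c5)O6)[C@H](O)[C@@H](c5ccc(OCc9ccccc9)c(OCc9ccccc9)c5)O7 | intermediate
24 | epicatechin-(4β→6)-catechin-(4α→6)-catechin | Oc1cc(O)c2c(c1)O[C@H](c1ccc(O)c(O)c1)[C@H](O)[C@H]2c1c(O)cc2c(c1O)[C@@H](c1c(O)cc3c(c1O)C[C@H](O)[C@@H](c1ccc(O)c(O)c1)O3)[C@H](O)[C@@H](c1ccc(O)c(O)c1)O2 | target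

Total step count: 18. Longest linear sequence: 13 steps (9 to 24, steps 6–18). Steps 1–2 and 3–5 are side branches.

Steps most likely to fail

Step 16.
- **What may go wrong:** the benzylic and propargylic C2–O bonds may ionise under the Lewis acid, with loss of configuration or of the phenol. A flanking benzyl ether oxygen may attack the alkyne. The second closure may stall at the crowded internal alkyne.
- **Fallback:** cationic interflavan coupling with bromine capping. It sets out from 12 and comes back at 24.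
- Purchased (+)-catechin is benzylated (BnBr, K2CO3, DMF) to 5,7,3',4'-tetra-O-benzylcatechin F1.
- NBS in CH2Cl2 at low temperature brominates the most nucleophilic carbon, C8. This gives 8-bromo-tetra-O-benzylcatechin F2, in which C6 is the only free ring A carbon.
- Part of F2 is oxidised with DDQ and 2-ethoxyethanol to 8-bromo-4β-(2-ethoxyethoxy)-tetra-O-benzylcatechin F3.
- Coupling of F3 with an excess of F2 (TMSOTf, CH2Cl2, −78 °C) should follow the 3,4-trans preference of 2,3-trans C4 cations. It should give 8-bromo-tetra-O-benzylcatechin-(4α→6)-8-bromo-tetra-O-benzylcatechin F4.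
- C6 of the upper unit is the only free nucleophilic carbon of F4. Coupling with 12 under the same conditions should therefore give the dibromo trideca-O-benzyl trimer F5.
- H2 over Pd(OH)2/C with Et3N removes both bromines and all benzyl groups and gives 24.

Step 17.
- **What may go wrong:** borane may add slowly to the crowded trisubstituted C3=C4 bond of the middle unit. During that time the Lewis-acidic C3–BH2 groups already formed can expel O1, opening the ring by β-elimination. The facial bias may also be weak, because the C4 aryl group shields both faces.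
- **Fallback:** nucleophilic instead of electrophilic boron. It sets out from 21 and comes back at 23.
- Copper-catalysed protoboration (B2pin2, CuCl, Xantphos, NaOt-Bu, MeOH, THF, rt) adds boryl-copper syn, with boron on C3 and copper on benzylic C4, anti to the C2 aryl group.
- Protonation of the C4–Cu bond with retention gives the isolable, weakly Lewis-acidic bis(C3-pinacolboronate) F6.
- After purification F6 is oxidised with NaBO3·4H2O in THF/H2O, with retention, to 23.

Step 13 (the same concern applies to step 3).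
- **What may go wrong:** the oxyphosphonium salt of the doubly activated alcohol may partly ionise, which would erode the configuration of the later C2.
- **Fallback:** catalyst-controlled C–O bond formation instead of inversion. It sets out from 4 and 16 and comes back at 17.
- Compound 4 is acetylated (Ac2O, pyridine) to (R)-1-[3,4-bis(benzyloxy)phenyl]prop-2-yn-1-yl acetate F7.
- Enantioselective propargylic etherification follows, with (CuOTf)2·C6H6 (5 mol %), a chiral pybox ligand (antipode chosen for the S ether) and i-Pr2NEt in ClCH2CH2Cl at −10 °C. It passes through a planar copper allenylidene that erases the centre of F7.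
- Phenol 16 adds to the face left open by the ligand and gives 17.

Further compounds
F1 | step 16 | 5,7,3',4'-tetra-O-benzylcatechin | O(Cc9ccccc9)c1cc(OCc9ccccc9)c2c(c1)O[C@H](c5ccc(OCc9ccccc9)c(OCc9ccccc9)c5)[C@@H](O)C2
F2 | step 16 | 8-bromo-tetra-O-benzylcatechin | O(Cc9ccccc9)c1cc(OCc9ccccc9)c2c(c1Br)O[C@H](c5ccc(OCc9ccccc9)c(OCc9ccccc9)c5)[C@@H](O)C2
F3 | step 16 | 8-bromo-4β-(2-ethoxyethoxy)-tetra-O-benzylcatechin | O(Cc9ccccc9)c1cc(OCc9ccccc9)c2c(c1Br)O[C@H](c5ccc(OCc9ccccc9)c(OCc9ccccc9)c5)[C@@H](O)[C@H]2OCCOCC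
F4 | step 16 | 8-bromo-tetra-O-benzylcatechin-(4α→6)-8-bromo-tetra-O-benzylcatechin | O(Cc9ccccc9)c1cc(OCc9ccccc9)c2c(c1Br)O[C@H](c5ccc(OCc9ccccc9)c(OCc9ccccc9)c5)[C@@H](O)[C@@H]2c4c(OCc9ccccc9)c(Br)c6c(c4OCc9ccccc9)C[C@H](O)[C@@H](c5ccc(OCc9ccccc9)c(OCc9ccccc9)c5)O6
F5 | step 16 | dibromo trideca-O-benzyl trimer | O(Cc9ccccc9)c1cc(OCc9ccccc9)c2c(c1)O[C@H](c5ccc(OCc9ccccc9)c(OCc9ccccc9)c5)[C@H](OCc9ccccc9)[C@H]2c3c(OCc9ccccc9)c(Br)c7c(c3OCc9ccccc9)[C@@H](c4c(OCc9ccccc9)c(Br)c6c(c4OCc9ccccc9)C[C@H](O)[C@@H](c5ccc(OCc9ccccc9)c(OCc9ccccc9)c5)O6)[C@H](O)[C@@H](c5ccc(OCc9ccccc9)c(OCc9ccccc9)c5)O7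
F6 | step 17 | bis(C3-pinacolboronate) | O(Cc9ccccc9)c1cc(OCc9ccccc9)c2c(c1)O[C@H](c5ccc(OCc9ccccc9)c(OCc9ccccc9)c5)[C@H](OCc9ccccc9)[C@H]2c3c(OCc9ccccc9)cc7c(c3OCc9ccccc9)[C@@H](c4c(OCc9ccccc9)cc6c(c4OCc9ccccc9)C[C@H](B8OC(C)(C)C(C)(C)O8)[C@@H](c5ccc(OCc9ccccc9)c(OCc9ccccc9)c5)O6)[C@H](B8OC(C)(C)C(C)(C)O8)[C@@H](c5ccc(OCc9ccccc9)c(OCc9ccccc9)c5)O7
F7 | step 13 | (R)-1-[3,4-bis(benzyloxy)phenyl]prop-2-yn-1-yl acetate | CC(=O)O[C@@H](c1ccc(OCc2ccccc2)c(OCc2ccccc2)c1)C#C
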